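**Strategy.** The route rests on disconnecting the bond between the cyclobutane methine C5 (the one-carbon bridge of the bicyclo[3.1.1]heptenone that bears no methyl) and the gem-dimethyl carbon C6 of the seven-membered ring. C5 is first made as the carbonyl of a bicyclo[3.1.1]heptan-6-one by intramolecular vinylketene–alkene [2+2] cycloaddition. The key step is an intramolecular aldol addition: the only possible enolate (at C6) of a (Z)-enone tethered to the opposite bridge carbon C10 attacks this cyclobutanone, which cannot enolise because both its neighbours (C4, C11) are bridgeheads of the four-membered ring C4–C5–C11–C10 and which is strain-activated, closing the seven-membered ring and creating quaternary C6; the tertiary C5 oxygen is then excised by radical deoxygenation.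

Key step: step 9

Remark: atom labels C1–C11 follow longipinane numbering (C1 ketone carbon, C2=C3 enone alkene, C4 and C11 bridgeheads, C5 and C10 one-carbon bridges, C6 the CMe2 carbon, C7–C9 the oxygenated carbons); commercial (E)-3-methylpent-2-en-4-yn-1-ol is assumed to be the pure E isomer.

**Route**

Step 1
Reactants: 1 (E)-3-methylpent-2-en-4-yn-1-ol
Product: 2 (E)-3-methylpent-2-en-4-ynal
Conditions: MnO2 (excess), CH2Cl2, rt; used as a solution
Reagents that add atoms: none
Why: Allylic alcohol oxidation with MnO2 should convert the primary allylic alcohol into the enal without touching the terminal alkyne or the (E)-alkene.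

Step 2
Reactants: 3 methyl 3-methylbut-2-enoate
Product: 5 tert-butyl[(1-methoxy-3-methylbuta-1,3-dien-1-yl)oxy]dimethylsilane, via lithium dienolate 4 (not isolated)
Conditions: LiN(iPr)2, THF, −78 °C; TBSCl, DMPU, −78 °C → rt
Reagents that add atoms: tert-butyldimethylsilyl chloride CC(C)(C)[Si](C)(C)Cl
Why: γ-Deprotonation of the enoate and O-silylation of the lithium dienolate (silyl ketene acetal formation) should give the silyl dienol ether needed for the vinylogous aldol addition.

Step 3
Reactants: 2 (E)-3-methylpent-2-en-4-ynal; 5 tert-butyl[(1-methoxy-3-methylbuta-1,3-dien-1-yl)oxy]dimethylsilane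
Product: 7 methyl (5S,2E,6E)-5-hydroxy-3,7-dimethylnona-2,6-dien-8-ynoate, via trichlorosilyl ether 6 (not isolated)
Conditions: SiCl4 (1.1 equiv), chiral bisphosphoramide derived from N,N'-dimethyl-1,1'-binaphthyl-2,2'-diamine with a pentane-1,5-diyl linker (5 mol %, the antipode that directs attack to the Si face of the aldehyde), iPr2NEt (10 mol %), CH2Cl2, −78 °C; aq. NaHCO3
Reagents that add atoms: none
Why: In this Lewis-base-activated SiCl4 vinylogous Mukaiyama aldol addition the catalyst-bound trichlorosilyl cation activates the conjugated aldehyde and the dienolate attacks through its γ-carbon on the Si face, which should set the carbinol centre (later C1) as S under catalyst control and give the (2E)-enoate.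

Step 4
Reactants: 7 methyl (5S,2E,6E)-5-hydroxy-3,7-dimethylnona-2,6-dien-8-ynoate
Product: 8 methyl (5S,2E,6E)-3,7-dimethyl-5-(triethylsilyloxy)nona-2,6-dien-8-ynoate
Conditions: TESCl, imidazole, CH2Cl2, 0 °C
Reagents that add atoms: triethylsilyl chloride CC[Si](Cl)(CC)CC
Why: Silyl ether formation masks the alcohol with a group that should survive ketene generation and base and can later be removed in the presence of a TBS ether.

Step 5
Reactants: 8 methyl (5S,2E,6E)-3,7-dimethyl-5-(triethylsilyloxy)nona-2,6-dien-8-ynoate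
Product: 9 (5S,2E,6E)-3,7-dimethyl-5-(triethylsilyloxy)nona-2,6-dien-8-ynoic acid
Conditions: LiOH·H2O, THF/MeOH/H2O, rt; aq. HCl to pH 4 at 0 °C
Reagents that add atoms: lithium hydroxide [Li+].[OH-]
Why: Saponification of the methyl ester should leave the silyl ether, the alkyne and both alkene geometries untouched.

Step 6
Reactants: 9 (5S,2E,6E)-3,7-dimethyl-5-(triethylsilyloxy)nona-2,6-dien-8-ynoic acid
Product: 12 (4S)-7-ethynyl-7-methyl-2-methylidene-4-(triethylsilyloxy)bicyclo[3.1.1]heptan-6-one (ethynyl anti and methyl syn to the C2–C4 bridge; silyloxy group on the side of the carbonyl bridge), via acid chloride 10 (not isolated), via vinylketene 11 (not isolated)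
Conditions: 1-chloro-N,N,2-trimethylprop-1-en-1-amine, CH2Cl2, 0 °C → rt; then slow addition to Et3N, toluene, 110 °C (high dilution)
Reagents that add atoms: none
Why: Intramolecular vinylketene–alkene [2+2] cycloaddition: γ-dehydrochlorination at the methyl group cis to the acyl chloride gives vinylketene 11, whose carbonyl carbon bonds to the less substituted alkene carbon (C11) and whose α-carbon bonds to the methyl- and ethynyl-bearing carbon (C10) to give the bridged bicyclo[3.1.1]heptan-6-one, suprafacial addition to the (E)-alkene placing ethynyl anti and methyl syn to the three-carbon bridge, while A(1,3) strain with the cis methyl on C10 keeps the C1–H in the alkene plane so that the tether delivers the ketene to a single face and the (S)-silyloxy centre fixes C4, C10 and C11 in the required absolute sense.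

Step 7
Reactants: 12 (4S)-7-ethynyl-7-methyl-2-methylidene-4-(triethylsilyloxy)bicyclo[3.1.1]heptan-6-one; 13 2-methylpropanoyl chloride
Product: 14 (4S)-7-methyl-2-methylidene-7-(4-methyl-3-oxopent-1-yn-1-yl)-4-(triethylsilyloxy)bicyclo[3.1.1]heptan-6-one
Conditions: PdCl2(PPh3)2 (2 mol %), CuI (4 mol %), Et3N, THF, rt
Reagents that add atoms: none
Why: Acyl Sonogashira coupling of the terminal alkyne with the acid chloride should give the ynone directly, the non-enolisable cyclobutanone being inert to the amine base.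

Step 8
Reactants: 14 (4S)-7-methyl-2-methylidene-7-(4-methyl-3-oxopent-1-yn-1-yl)-4-(triethylsilyloxy)bicyclo[3.1.1]heptan-6-one
Product: 15 (4S)-7-methyl-2-methylidene-7-[(1Z)-4-methyl-3-oxopent-1-en-1-yl]-4-(triethylsilyloxy)bicyclo[3.1.1]heptan-6-one
Conditions: H2 (1 atm), Pd/CaCO3 poisoned with Pb(OAc)2 (Lindlar catalyst), quinoline, EtOAc, rt; used promptly
Reagents that add atoms: none
Why: Lindlar semihydrogenation adds H2 in a syn fashion to give the (Z)-enone that the ring closure needs, and should spare the 1,1-disubstituted alkene and both ketones.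

Step 9
Reactants: 15 (4S)-7-methyl-2-methylidene-7-[(1Z)-4-methyl-3-oxopent-1-en-1-yl]-4-(triethylsilyloxy)bicyclo[3.1.1]heptan-6-one
Product: 18 methyl (1S)-7-oxo-1-(triethylsilyloxy)longipina-3(15),8-dien-5-yl oxalate (exocyclic methylene on C3; C5–O syn to the C1–C3 bridge), via lithium dienolate 16 (not isolated), via lithium aldolate 17 (not isolated)
Conditions: LiN(SiMe3)2 (1.1 equiv), THF, −78 → −30 °C; then ClC(O)CO2Me, −78 °C
Reagents that add atoms: methyl chlorooxoacetate COC(=O)C(Cl)=O
Why: LiN(SiMe3)2 removes the only enolisable hydrogen of 15 (C6–H; C8 is sp2 and the cyclobutanone α-carbons C4 and C11 are bridgeheads) to give cross-conjugated dienolate 16, whose C6 terminus adds to the C5 carbonyl to give lithium aldolate 17, which is acylated in the flask so that the addition cannot revert and the tertiary oxygen is already armed for removal. The closest known reaction type is the intramolecular ketone–ketone aldol addition (aldol cyclisation) with in situ O-acylation of the aldolate. The seven-membered ring C5–C6–C7–C8–C9–C10–C4 is closed in the 7-(enolendo)-exo-trig mode. The only new stereocentre, C5, is controlled by the ring system: the tether is anchored on the exo face of C10, 1,3-cis across the four-membered ring, so C6 can reach C5 only from the face anti to the C1–C3 bridge and the oxygen is pushed to the endo face; C6 is not stereogenic. The step needs C-attack of a fully substituted enolate on a ketone in competition with retro-aldol cleavage; this is secured by the single enolisation site, the (Z)-alkene that holds C6 within bonding distance of C5, and the relief of cyclobutanone angle strain on sp2-to-sp3 rehybridisation of C5.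

Step 10
Reactants: 18 methyl (1S)-7-oxo-1-(triethylsilyloxy)longipina-3(15),8-dien-5-yl oxalate
Product: 19 (1S)-1-(triethylsilyloxy)longipina-3(15),8-dien-7-one
Conditions: Bu3SnH (3 equiv, 0.3 M), AIBN (cat.), toluene, 100 °C
Reagents that add atoms: none
Why: Barton–McCombie-type radical deoxygenation of the tertiary methyl oxalate gives the C5 cyclobutyl radical, which cannot eliminate (both β-hydrogens sit on bridgeheads) and should take hydrogen on its only open lobe, so that C5–H ends syn to the C1–C3 bridge as the ring system dictates, the high stannane concentration suppressing a 1,2-acyl shift to C6.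

Step 11
Reactants: 19 (1S)-1-(triethylsilyloxy)longipina-3(15),8-dien-7-one
Product: 21 (1S,7R)-1-(triethylsilyloxy)longipina-3(15),8-dien-7-ol (7β-hydroxy), via catechol borate ester 20 (not isolated)
Conditions: (S)-2-methyl-CBS-oxazaborolidine [(S)-1-methyl-3,3-diphenyltetrahydro-1H,3H-pyrrolo[1,2-c][1,3,2]oxazaborole] (0.3 equiv), catecholborane, toluene, −78 °C; aq. NaOH work-up
Reagents that add atoms: none
Why: Corey–Bakshi–Shibata reduction should deliver hydride in the 1,2-sense under catalyst control, with the quaternary C6 flank as the large and the ring alkenyl CH as the small substituent, to set C7 (7R here, 7S in the target) on a skeleton whose two carbonyl faces are almost mirror-related and therefore offer no opposing substrate bias.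

Step 12
Reactants: 21 (1S,7R)-1-(triethylsilyloxy)longipina-3(15),8-dien-7-ol
Product: 22 (1S,7R)-7-(tert-butyldimethylsilyloxy)-1-(triethylsilyloxy)longipina-3(15),8-diene
Conditions: TBSOTf, 2,6-lutidine, CH2Cl2, −78 → 0 °C
Reagents that add atoms: tert-butyldimethylsilyl trifluoromethanesulfonate CC(C)(C)[Si](C)(C)OS(=O)(=O)C(F)(F)F
Why: Silylation with the reactive triflate should protect the hindered neopentyl allylic alcohol, so that C7–O survives the oxidation at C1 and later steers the dihydroxylation.

Step 13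
Reactants: 22 (1S,7R)-7-(tert-butyldimethylsilyloxy)-1-(triethylsilyloxy)longipina-3(15),8-diene
Product: 23 (1S,7R)-7-(tert-butyldimethylsilyloxy)longipina-3(15),8-dien-1-ol
Conditions: PPTS (cat.), MeOH/CH2Cl2, 0 °C
Reagents that add atoms: none
Why: Acid-catalysed methanolysis cleaves a triethylsilyl ether far faster than the bulkier, neopentyl TBS ether (selective silyl ether cleavage).

Step 14
Reactants: 23 (1S,7R)-7-(tert-butyldimethylsilyloxy)longipina-3(15),8-dien-1-ol
Product: 25 (7R)-7-(tert-butyldimethylsilyloxy)longipina-2,8-dien-1-one, via β,γ-unsaturated ketone 24 (not isolated)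
Conditions: Dess–Martin periodinane, CH2Cl2, rt; filtration through basic alumina; then DBU (0.2 equiv), CH2Cl2, rt
Reagents that add atoms: none
Why: Dess–Martin oxidation gives the C1 ketone and base-mediated alkene isomerisation through the C2 dienolate should move the exocyclic alkene into conjugation, C11 being a bridgehead that cannot epimerise.

Step 15
Reactants: 25 (7R)-7-(tert-butyldimethylsilyloxy)longipina-2,8-dien-1-one
Product: 26 7β-(tert-butyldimethylsilyloxy)-8α,9α-dihydroxylongipin-2-en-1-one
Conditions: OsO4 (5 mol %), NMO, acetone/H2O, rt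
Reagents that add atoms: osmium tetroxide O=[Os](=O)(=O)=O; N-methylmorpholine N-oxide C[N+]1([O-])CCOCC1
Why: Upjohn dihydroxylation should take place at the cis-disubstituted C8=C9 alkene rather than at the deactivated enone alkene and from the face anti to the allylic C7 silyloxy group, setting C8 and C9 cis to each other and trans to O7.

Step 16
Reactants: 26 7β-(tert-butyldimethylsilyloxy)-8α,9α-dihydroxylongipin-2-en-1-one; 27 angelic acid [(Z)-2-methylbut-2-enoic acid]
Product: 29 8α-angeloyloxy-7β-(tert-butyldimethylsilyloxy)-9α-hydroxylongipin-2-en-1-one, via mixed anhydride 28 (not isolated)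
Conditions: 27, 2,4,6-trichlorobenzoyl chloride, Et3N, toluene, rt; then 26, 75 °C (no DMAP)
Reagents that add atoms: none
Why: Yamaguchi esterification through the bulky mixed anhydride should acylate the equatorial C8 hydroxyl in preference to the axial, neopentyl-type C9 hydroxyl, and the absence of a nucleophilic catalyst avoids isomerisation of the angelate to the tiglate.

Step 17
Reactants: 29 8α-angeloyloxy-7β-(tert-butyldimethylsilyloxy)-9α-hydroxylongipin-2-en-1-one; 30 3-methylbutanoyl chloride
Product: 31 8α-angeloyloxy-7β-(tert-butyldimethylsilyloxy)-9α-(3-methylbutanoyloxy)longipin-2-en-1-one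
Conditions: pyridine, DMAP (cat.), CH2Cl2, 0 °C → rt
Reagents that add atoms: none
Why: Nucleophile-catalysed acylation with the acid chloride should esterify the remaining hindered C9 hydroxyl, the low temperature limiting 8-to-9 acyl migration.

Step 18
Reactants: 31 8α-angeloyloxy-7β-(tert-butyldimethylsilyloxy)-9α-(3-methylbutanoyloxy)longipin-2-en-1-one
Product: 32 (4R,5S,7S,8R,9S,10R,11R)-8-angeloyloxy-7-hydroxy-9-(3-methylbutanoyloxy)longipin-2-en-1-one (CNP0151972.1)
Conditions: HF·pyridine, pyridine, THF, 0 °C → rt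
Reagents that add atoms: none
Why: Fluoride-mediated desilylation under weakly acidic conditions should free the C7 hydroxyl without ester cleavage, acyl migration or angelate isomerisation.

**Compound list**

1 | (E)-3-methylpent-2-en-4-yn-1-ol | C#C/C(C)=C/CO | starting material
2 | (E)-3-methylpent-2-en-4-ynal | C#C/C(C)=C/C=O | intermediate
3 | methyl 3-methylbut-2-enoate | COC(=O)C=C(C)C | starting material
4 | lithium 1-methoxy-3-methylbuta-1,3-dien-1-olate | C=C(C)C=C(OC)O[Li] | intermediate (not isolated)
5 | tert-butyl[(1-methoxy-3-methylbuta-1,3-dien-1-yl)oxy]dimethylsilane | C=C(C)C=C(OC)O[Si](C)(C)C(C)(C)C | intermediate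
6 | methyl (5S,2E,6E)-3,7-dimethyl-5-(trichlorosilyloxy)nona-2,6-dien-8-ynoate | COC(=O)/C=C(\C)C[C@H](O[Si](Cl)(Cl)Cl)/C=C(\C)C#C | intermediate (not isolated)
7 | methyl (5S,2E,6E)-5-hydroxy-3,7-dimethylnona-2,6-dien-8-ynoate | COC(=O)/C=C(\C)C[C@H](O)/C=C(\C)C#C | intermediate
8 | methyl (5S,2E,6E)-3,7-dimethyl-5-(triethylsilyloxy)nona-2,6-dien-8-ynoate | COC(=O)/C=C(\C)C[C@H](O[Si](CC)(CC)CC)/C=C(\C)C#C | intermediate
9 | (5S,2E,6E)-3,7-dimethyl-5-(triethylsilyloxy)nona-2,6-dien-8-ynoic acid | OC(=O)/C=C(\C)C[C@H](O[Si](CC)(CC)CC)/C=C(\C)C#C | intermediate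
10 | (5S,2E,6E)-3,7-dimethyl-5-(triethylsilyloxy)nona-2,6-dien-8-ynoyl chloride | ClC(=O)/C=C(\C)C[C@H](O[Si](CC)(CC)CC)/C=C(\C)C#C | intermediate (not isolated)
11 | (5S,6E)-7-methyl-3-methylidene-5-(triethylsilyloxy)nona-1,6-dien-8-yn-1-one (vinylketene) | O=C=CC(=C)C[C@H](O[Si](CC)(CC)CC)/C=C(\C)C#C | intermediate (not isolated)
12 | (4S)-7-ethynyl-7-methyl-2-methylidene-4-(triethylsilyloxy)bicyclo[3.1.1]heptan-6-one | O=C1[C@H]2[C@@H](O[Si](CC)(CC)CC)CC(=C)[C@@H]1[C@@]2(C)C#C | intermediate
13 | 2-methylpropanoyl chloride | CC(C)C(Cl)=O | starting material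
14 | (4S)-7-methyl-2-methylidene-7-(4-methyl-3-oxopent-1-yn-1-yl)-4-(triethylsilyloxy)bicyclo[3.1.1]heptan-6-one | O=C1[C@H]2[C@@H](O[Si](CC)(CC)CC)CC(=C)[C@@H]1[C@@]2(C)C#CC(=O)C(C)C | intermediate
15 | (4S)-7-methyl-2-methylidene-7-[(1Z)-4-methyl-3-oxopent-1-en-1-yl]-4-(triethylsilyloxy)bicyclo[3.1.1]heptan-6-one | O=C1[C@H]2[C@@H](O[Si](CC)(CC)CC)CC(=C)[C@@H]1[C@@]2(C)/C=C\C(=O)C(C)C | intermediate
16 | lithium dienolate of 15 (enolate at C6=C7) | O=C1[C@H]2[C@@H](O[Si](CC)(CC)CC)CC(=C)[C@@H]1[C@@]2(C)/C=C\C(O[Li])=C(C)C | intermediate (not isolated)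
17 | lithium (1S)-7-oxo-1-(triethylsilyloxy)longipina-3(15),8-dien-5-olate | O=C1C=C[C@]2(C)[C@H]3C(=C)C[C@H](O[Si](CC)(CC)CC)[C@@H]2[C@@]3(O[Li])C1(C)C | intermediate (not isolated)
18 | methyl (1S)-7-oxo-1-(triethylsilyloxy)longipina-3(15),8-dien-5-yl oxalate | O=C1C=C[C@]2(C)[C@H]3C(=C)C[C@H](O[Si](CC)(CC)CC)[C@@H]2[C@@]3(OC(=O)C(=O)OC)C1(C)C | intermediate
19 | (1S)-1-(triethylsilyloxy)longipina-3(15),8-dien-7-one | O=C1C=C[C@]2(C)[C@H]3C(=C)C[C@H](O[Si](CC)(CC)CC)[C@@H]2[C@H]3C1(C)C | intermediate
20 | catechol borate ester of 21 | c1ccc2OB(O[C@@H]3C=C[C@]4(C)[C@H]5C(=C)C[C@H](O[Si](CC)(CC)CC)[C@@H]4[C@H]5C3(C)C)Oc2c1 | intermediate (not isolated)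
21 | (1S,7R)-1-(triethylsilyloxy)longipina-3(15),8-dien-7-ol | O[C@@H]1C=C[C@]2(C)[C@H]3C(=C)C[C@H](O[Si](CC)(CC)CC)[C@@H]2[C@H]3C1(C)C | intermediate
22 | (1S,7R)-7-(tert-butyldimethylsilyloxy)-1-(triethylsilyloxy)longipina-3(15),8-diene | CC(C)(C)[Si](C)(C)O[C@@H]1C=C[C@]2(C)[C@H]3C(=C)C[C@H](O[Si](CC)(CC)CC)[C@@H]2[C@H]3C1(C)C | intermediate
23 | (1S,7R)-7-(tert-butyldimethylsilyloxy)longipina-3(15),8-dien-1-ol | CC(C)(C)[Si](C)(C)O[C@@H]1C=C[C@]2(C)[C@H]3C(=C)C[C@H](O)[C@@H]2[C@H]3C1(C)C | intermediate
24 | (7R)-7-(tert-butyldimethylsilyloxy)longipina-3(15),8-dien-1-one | CC(C)(C)[Si](C)(C)O[C@@H]1C=C[C@]2(C)[C@H]3C(=C)CC(=O)[C@@H]2[C@H]3C1(C)C | intermediate (not isolated)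
25 | (7R)-7-(tert-butyldimethylsilyloxy)longipina-2,8-dien-1-one | CC(C)(C)[Si](C)(C)O[C@@H]1C=C[C@]2(C)[C@H]3C(C)=CC(=O)[C@@H]2[C@H]3C1(C)C | intermediate
26 | 7β-(tert-butyldimethylsilyloxy)-8α,9α-dihydroxylongipin-2-en-1-one | CC(C)(C)[Si](C)(C)O[C@@H]1[C@@H](O)[C@@H](O)[C@]2(C)[C@H]3C(C)=CC(=O)[C@@H]2[C@H]3C1(C)C | intermediate
27 | angelic acid [(Z)-2-methylbut-2-enoic acid] | C/C=C(/C)C(=O)O | starting material
28 | angelic 2,4,6-trichlorobenzoic anhydride | C/C=C(/C)C(=O)OC(=O)c1c(Cl)cc(Cl)cc1Cl | intermediate (not isolated)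
29 | 8α-angeloyloxy-7β-(tert-butyldimethylsilyloxy)-9α-hydroxylongipin-2-en-1-one | CC(C)(C)[Si](C)(C)O[C@@H]1[C@@H](OC(=O)/C(C)=C\C)[C@@H](O)[C@]2(C)[C@H]3C(C)=CC(=O)[C@@H]2[C@H]3C1(C)C | intermediate
30 | 3-methylbutanoyl chloride | CC(C)CC(Cl)=O | starting material
31 | 8α-angeloyloxy-7β-(tert-butyldimethylsilyloxy)-9α-(3-methylbutanoyloxy)longipin-2-en-1-one | CC(C)(C)[Si](C)(C)O[C@@H]1[C@@H](OC(=O)/C(C)=C\C)[C@@H](OC(=O)CC(C)C)[C@]2(C)[C@H]3C(C)=CC(=O)[C@@H]2[C@H]3C1(C)C | intermediate
32 | (4R,5S,7S,8R,9S,10R,11R)-8-angeloyloxy-7-hydroxy-9-(3-methylbutanoyloxy)longipin-2-en-1-one | C/C=C(/C)C(=O)O[C@@H]1[C@@H](O)C(C)(C)[C@@H]2[C@H]3C(=O)C=C(C)[C@@H]2[C@@]3(C)[C@@H]1OC(=O)CC(C)C | target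

**Step count and risks**

Total step count: 18. Longest linear sequence: 17 steps (steps 1 and 3–18; step 2 prepares the dienolate on a side branch).

Steps most likely to fail:

1. Step 9 (key step). The aldol equilibrium may lie on the side of the open enolate, because the aldolate carries two adjacent fully substituted carbons; the acylating agent would then capture the enolate oxygen. Fallback, setting out from 15 and returning at 18: soft enolisation (TMSOTf, Et3N, CH2Cl2, 0 °C) would give the trimethylsilyl dienol ether F1. A TiCl4-promoted intramolecular Mukaiyama aldol addition (CH2Cl2, −78 °C) would close the ring under kinetic control as a titanium chelate and give, after work-up, the β-hydroxy ketone F2. Separate acylation (methyl chlorooxoacetate, pyridine, DMAP, CH2Cl2, 0 °C) would then lead to 18.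

2. Step 6. Oligomerisation of the vinylketene may outrun the cycloaddition, because the ethynyl group lowers the nucleophilicity of the C10=C11 alkene, and the facial control may erode at 110 °C. Fallback, setting out from 9 and returning at 12: amide formation (dimethylamine hydrochloride, EDC·HCl, HOBt, iPr2NEt, CH2Cl2) would give the N,N-dimethylamide F3. Activation with Tf2O and 2,4,6-collidine in 1,2-dichloroethane at 80 °C would generate the far more electrophilic vinylketeniminium triflate F4, whose intramolecular [2+2] cycloaddition should give the cyclobutaniminium triflate F5 under the same A(1,3) control. Hydrolysis with aq. NaHCO3 would release 12.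

3. Step 11. Facial discrimination by the oxazaborolidine may be poor, because both flanks of the C7 carbonyl are bulky and the skeleton gives no substrate bias. Fallback, setting out from 19 and returning at 21: Luche reduction (NaBH4, CeCl3·7H2O, MeOH, −40 °C) would give 21 together with its C7 epimer, the (1S,7S)-alcohol F6. After chromatographic separation, F6 would be re-oxidised with MnO2 (CH2Cl2, rt) to 19 and recycled.

Further compounds
F1 | step 9 | (4S)-7-methyl-2-methylidene-7-[(1Z)-4-methyl-3-(trimethylsilyloxy)penta-1,3-dien-1-yl]-4-(triethylsilyloxy)bicyclo[3.1.1]heptan-6-one | O=C1[C@H]2[C@@H](O[Si](CC)(CC)CC)CC(=C)[C@@H]1[C@@]2(C)/C=C\C(O[Si](C)(C)C)=C(C)C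
F2 | step 9 | (1S)-5-hydroxy-1-(triethylsilyloxy)longipina-3(15),8-dien-7-one | O=C1C=C[C@]2(C)[C@H]3C(=C)C[C@H](O[Si](CC)(CC)CC)[C@@H]2[C@@]3(O)C1(C)C
F3 | step 6 | (5S,2E,6E)-N,N,3,7-tetramethyl-5-(triethylsilyloxy)nona-2,6-dien-8-ynamide | CN(C)C(=O)/C=C(\C)C[C@H](O[Si](CC)(CC)CC)/C=C(\C)C#C
F4 | step 6 | vinylketeniminium triflate derived from F3 | C[N+](C)=C=CC(=C)C[C@H](O[Si](CC)(CC)CC)/C=C(\C)C#C.[O-]S(=O)(=O)C(F)(F)F
F5 | step 6 | N,N-dimethyliminium triflate of ketone 12 | C[N+](C)=C1[C@H]2[C@@H](O[Si](CC)(CC)CC)CC(=C)[C@@H]1[C@@]2(C)C#C.[O-]S(=O)(=O)C(F)(F)F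
F6 | step 11 | (1S,7S)-1-(triethylsilyloxy)longipina-3(15),8-dien-7-ol | O[C@H]1C=C[C@]2(C)[C@H]3C(=C)C[C@H](O[Si](CC)(CC)CC)[C@@H]2[C@H]3C1(C)C
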